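**Remark on the chemistry:** which antipode of the BINOL ligand delivers the (2R,3S) adduct in step 5 cannot be fixed on paper; the ligand is therefore defined as the one that gives this configuration.

## Structural features

The target is a dihydroflavonol: a chroman-4-one in which the phloroglucinol-type ring A (chelated free 5-OH, 7-O-prenyl ether) is fused to the pyranone ring C, and the guaiacyl ring B (4-hydroxy-3-methoxyphenyl) is attached at C2. The only stereocentres, C2 (aryl, O1) and C3 (hydroxyl), are neighbours in ring C, both R and 2,3-trans. C3 lies alpha to the C4 ketone and C2 is a benzylic ether para to a free phenol, so base can open ring C to a quinone methide or chalcone (epimerisation at C2, loss of C3) and air then leads on to the flavonol; the prenyl ether in turn excludes hydrogenolysis, strong acid and unselective oxidants. The real difficulty is therefore to set the C2/C3 pair in absolute and relative terms beside a ketone while telling four oxygens apart (5-OH, 3-OH and 4'-OH free, O7 prenylated). In open-chain form C3 bears one hydrogen, one oxygen, the C4 acyl group and the bond to C2, which is the pattern left when an acyl carbene takes up an alcohol oxygen and the resulting oxonium ylide is caught by an aldehyde; the key step uses this to form C3–O and C2–C3 in one operation from a ring A diazoketone, an alcohol and the ring B aldehyde. Because ring A is symmetric about its acyl axis before cyclisation, either ortho oxygen can become O1, so closing ring C at O1–C2 raises no regiochemical question and only has to invert the benzylic carbinol of a syn adduct to reach the trans product.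

## Logic of the disconnections

**14 from 13.** The O–Si bond of the ring B silyl ether is cut last. The free para-hydroxy benzylic ether of 14 is the most base- and oxidant-sensitive array of the sequence, so it is exposed only at the end. Nothing in the skeleton is simplified, but every earlier step may then use a phosphorus betaine and a quinone oxidant. The forward step must be a non-basic desilylation.

**13 from 12.** The benzylic C–O bond of the 4-methoxybenzyl ether on O3 is cut. This ether is the oxygen donor of the key step and keeps O3 inert during ring closure, so it costs no extra protection step. The forward step needs an oxidant that distinguishes this electron-rich benzyl ether from the prenyl ether and from ring B, which is why ring B is still silylated in 12.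

**12 from 11.** O1–C2 is cut, opening ring C. Both stereocentres then sit in an open-chain aldol where carbonyl addition can set them. The forward step must close the ether with clean inversion at the benzylic carbon: the (S)-carbinol of the (2R,3S) syn adduct becomes the (2R) centre of the trans ring. It must not eliminate across C2–C3 and must find only one free alcohol.

**11 from 10.** The two O–Si bonds on ring A are cut. These phenols have to stay masked up to the key step, because a free ortho hydroxyl would insert into the carbene. The forward step must remove two aryl silyl groups while keeping the ring B silyl ether and without retro-aldol cleavage.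

**10 from 6, 9 and 8.** C2–C3 and the C3–O ether bond are cut together. This is the largest simplification: an acyclic adduct with two stereocentres and three differentiated oxygens falls apart into a diazoketone, an alcohol and an aldehyde. The forward step has to trap the oxonium ylide with the aldehyde faster than it undergoes a 1,2-proton shift, and has to control both the syn relationship and the absolute sense.

**6 from 4 through 5.** The C=N2 bond is cut, returning the diazoketone to a methyl ketone. The forward step must activate the methyl group and transfer the diazo group without disturbing the two flanking aryl silyl ethers.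

**4 from 3, and 3 from 1 and 2.** The two O–Si bonds and then the O7–prenyl bond are cut, leading to a symmetric triphenol and an allylic bromide. The forward alkylation must select the para hydroxyl, which is the one not hydrogen-bonded to the acetyl group.

**8 from 7.** The O–Si bond on the aldehyde component is cut. The forward step is a simple silylation, and the silyl group is chosen bulky enough to survive until the last step.

## Other disconnections considered

**Alternative 1:** The cut is the aryl C8a–O1 bond, with C4 held at the alcohol level inside an acetonide. In the forward direction the open-chain bromide A2, whose benzylic C2 hydroxyl is the only free one, would be closed to A1 by an intramolecular Ullmann-type etherification (CuI, a diamine or amino acid ligand, Cs2CO3, hot toluene). No bond to a stereocentre is made or broken, so C2 and C3 are carried over with retention.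
- In its favour: the three contiguous oxygenated carbons of A2 can be fixed by conventional acyclic chemistry (for example asymmetric dihydroxylation of a cinnamyl unit followed by aryl addition). The closure needs no inversion, no diazo compound is handled, and benzyl ethers tolerate the hot basic coupling.
- Against it here: an ortho,ortho'-disubstituted, electron-rich aryl bromide is a slow partner for copper. After A1 the acetonide has to be opened and the benzylic C4 alcohol oxidised selectively beside the C3 alcohol. The benzyl ethers cannot be removed by hydrogenolysis once a prenyl group is present, so debenzylation, regioselective 7-O-prenylation and desilylation all have to follow late.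
- Comparison: the alternative is the equal or the better of the chosen plan on stereochemical security, since it uses retention instead of an inversion step and does not depend on a catalyst-controlled multicomponent event. It is clearly longer (roughly one and a half times the step count), carries C4 at the wrong oxidation level and spends steps on protecting-group exchange. The chosen plan delivers the C4 ketone, the prenyl ether and differentiated oxygens directly.

**Alternative 2:** The cut runs through O1–C2 and C3–C4 at once, a formal [4+2] retron. Forward, salicylaldehyde A4 and HC(OMe)3 under a chiral phosphoric acid would give the 4-methoxy ortho-quinone methide A6 as an ion pair with the chiral phosphate. A6 would add to the E-styrylboronate A5 in an inverse-demand hetero-Diels–Alder reaction to give A3. The E-alkene geometry translates into 2,3-trans, and later oxidation of the C–B bond would install O3 with retention.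
- In its favour: it is the most convergent option. Ring C and the C2/C3 pair arise in a single catalytic asymmetric step from two short fragments, and the relative configuration is secured by alkene geometry and not by a separate inversion.
- Against it here: a boryl-substituted styrene is a weak two-electron donor, so the cycloaddition has to compete with decomposition of A6. Oxidative C–B cleavage with basic peroxide endangers aryl silyl ethers. C4 emerges as a methyl ether that must be oxidised to the ketone at a benzylic position flanked by a free secondary alcohol, a prenyl ether and two electron-rich rings.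
- Comparison: on convergence, ring construction and step count the alternative is the equal or the better of the chosen plan (probably one or two steps shorter). On mechanism both rely on a chiral acid organising an ion pair or a metal enolate, so neither is ahead in predictability of the absolute sense. The chosen plan is ahead on functional-group outcome: C4 is a ketone from the start and O3 arrives already differentiated, which removes the late C4 oxidation that is the weak point of A3.

**Alternative 3:** The cut is C3–C4. Forward, dialdehyde A8, in which the O1–C2 aryl ether is already in place, would be treated with SmI2 (divalent samarium) in THF at low temperature. The two ketyl carbons would couple to close ring C as diol A7, cis at C3/C4 through samarium chelation and trans at C2/C3 because the aryl group stays equatorial.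
- In its favour: one step forms the C–C bond, the ring and both carbinols without protecting either. The reagent tolerates silyl ethers and the prenyl alkene, and no inversion and no diazo chemistry are involved.
- Against it here: carbonyl compounds with an alpha-aryloxy group tend to lose that group reductively with SmI2, which would sever O1–C2. The C2 hydrogen of A8 is benzylic, alpha to a formyl group and alpha to oxygen, so the only pre-existing stereocentre is configurationally fragile and all absolute control rests on it. A7 again needs selective oxidation of the C4 carbinol beside the C3 carbinol.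
- Comparison: the two plans are equal in the number of stereocentres set in the key step and roughly equal in length, and the alternative is the better in that ring C closes in the key step itself. The chosen plan is preferred because absolute configuration comes from a catalyst and not from a labile aldehyde, because C4 needs no redox correction, and because its main side reaction (premature proton shift) gives a reusable intermediate and not a cleaved skeleton.

Key step: step 5

## Route

Step 1
Reactants: 1 1-(2,4,6-trihydroxyphenyl)ethanone (2,4,6-trihydroxyacetophenone); 2 1-bromo-3-methylbut-2-ene (prenyl bromide)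
Product: 3 1-[2,6-dihydroxy-4-(3-methylbut-2-enyloxy)phenyl]ethanone
Conditions: 2 (1.05 equiv), K2CO3 (1.1 equiv), acetone, reflux
Reagents that add atoms: none
Why: Williamson etherification; the 4-OH is the most acidic hydroxyl and the only one not locked in a hydrogen bond to the acetyl oxygen, so one equivalent of 2 with a weak base should alkylate it preferentially, and K2CO3 in acetone favours O- over C-prenylation.

Step 2
Reactants: 3 1-[2,6-dihydroxy-4-(3-methylbut-2-enyloxy)phenyl]ethanone
Product: 4 1-[2,6-bis(tert-butyldimethylsilyloxy)-4-(3-methylbut-2-enyloxy)phenyl]ethanone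
Conditions: TBSCl (2.6 equiv), imidazole (5 equiv), DMAP (cat.), DMF, 40 °C
Reagents that add atoms: tert-butyldimethylsilyl chloride, CC(C)(C)[Si](C)(C)Cl
Why: Imidazole-promoted silylation of both chelated phenols; the silyl groups mask the ortho hydroxyls, which would otherwise insert into the carbene, and supply the steric screen needed in step 5.

Step 3
Reactants: 4 1-[2,6-bis(tert-butyldimethylsilyloxy)-4-(3-methylbut-2-enyloxy)phenyl]ethanone
Product: 6 2-diazo-1-[2,6-bis(tert-butyldimethylsilyloxy)-4-(3-methylbut-2-enyloxy)phenyl]ethanone, via trifluoroacetyl ketone 5 (not isolated)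
Conditions: LiN(SiMe3)2, THF, −78 °C; CF3CO2CH2CF3, −78 °C; cold 1 M HCl quench; then 4-AcNHC6H4SO2N3, Et3N, H2O (1 equiv), MeCN, rt
Reagents that add atoms: 2,2,2-trifluoroethyl trifluoroacetate, O=C(OCC(F)(F)F)C(F)(F)F (trifluoroacetyl group of 5 only); 4-acetamidobenzenesulfonyl azide, CC(=O)Nc1ccc(cc1)S(=O)(=O)N=[N+]=[N-] (diazo nitrogens of 6)
Why: Detrifluoroacetylative (Regitz-type deacylative) diazo transfer: Claisen trifluoroacetylation of the lithium enolate activates the methyl group as the 1,3-diketone 5, the sulfonyl azide transfers N2 to its central carbon, and the trifluoroacetyl group leaves as the N-sulfonyl amide. Low temperature and a mild amine base are chosen to keep the ortho silyl ethers in place.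

Step 4
Reactants: 7 4-hydroxy-3-methoxybenzaldehyde (vanillin)
Product: 8 3-methoxy-4-(triisopropylsilyloxy)benzaldehyde
Conditions: TIPSCl (1.1 equiv), imidazole (2 equiv), DMF, rt
Reagents that add atoms: triisopropylsilyl chloride, CC(C)[Si](Cl)(C(C)C)C(C)C
Why: Standard phenol silylation; the bulky triisopropylsilyl group is chosen so that it outlasts the fluoride treatment of step 6 and is removed only in step 9.

Step 5
Reactants: 6 2-diazo-1-[2,6-bis(tert-butyldimethylsilyloxy)-4-(3-methylbut-2-enyloxy)phenyl]ethanone; 9 (4-methoxyphenyl)methanol (4-methoxybenzyl alcohol); 8 3-methoxy-4-(triisopropylsilyloxy)benzaldehyde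
Product: 10 (2R,3S)-1-[2,6-bis(tert-butyldimethylsilyloxy)-4-(3-methylbut-2-enyloxy)phenyl]-3-hydroxy-2-(4-methoxybenzyloxy)-3-[3-methoxy-4-(triisopropylsilyloxy)phenyl]propan-1-one (syn)
Conditions: Rh2(OAc)4 (2 mol %), Zr(OtBu)4 (10 mol %), enantiopure 3,3'-I2-BINOL (12 mol %) of the sense that gives (2R,3S)-10, 4 Å MS, CH2Cl2, 0 °C; 6 added over 2 h to 8 (1.3 equiv) and 9 (1.2 equiv)
Reagents that add atoms: none
Why: Rh2(OAc)4 extrudes N2 from 6 to give an electrophilic acyl carbene on divalent rhodium, the oxygen of 9 adds to it (C3–O of the later ring), and the protic oxonium ylide relaxes to a Z-configured alpha-alkoxy enol(ate) that adds to aldehyde 8 held on the chiral BINOLate of tetravalent zirconium (C2–C3) before a 1,2-proton shift can occur. The closest known reaction type is the Rh2(OAc)4/chiral acid co-catalysed three-component coupling of diazo carbonyl compounds, alcohols and aldehydes by aldol-type interception of oxonium ylides. No ring is closed. The syn relationship of the two new stereocentres should follow from the Z enolate geometry (ether and enolate oxygens chelated) reacting through a closed Zimmerman–Traxler chair, and the absolute configuration, R at the alkoxy carbon and S at the carbinol, is set by the BINOL ligand that selects the aldehyde face. O–H capture should beat attack of the ortho silyloxy oxygens, cyclopropanation of the prenyl alkene and arene addition because the primary alcohol is far more nucleophilic and present in excess, the aryl silyl ether oxygens are poor and hindered donors, and the prenyl alkene sits para to the acyl group, out of intramolecular reach. Trapping is favoured over the proton shift because the medium is aprotic and holds only a slight excess of 9, because 8 is activated and held next to the enolate by zirconium, and because slow addition of 6 keeps the carbene concentration low. The ether formed on C3 leaves the benzylic hydroxyl as the only free alcohol for step 7.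

Step 6
Reactants: 10 (2R,3S)-1-[2,6-bis(tert-butyldimethylsilyloxy)-4-(3-methylbut-2-enyloxy)phenyl]-3-hydroxy-2-(4-methoxybenzyloxy)-3-[3-methoxy-4-(triisopropylsilyloxy)phenyl]propan-1-one
Product: 11 (2R,3S)-1-[2,6-dihydroxy-4-(3-methylbut-2-enyloxy)phenyl]-3-hydroxy-2-(4-methoxybenzyloxy)-3-[3-methoxy-4-(triisopropylsilyloxy)phenyl]propan-1-one
Conditions: TBAF (2.2 equiv), AcOH (2.5 equiv), THF, −20 → 0 °C
Reagents that add atoms: none
Why: Fluoride should cleave the two ring A aryl silyl ethers, whose phenoxide leaving groups are stabilised by the ortho acyl group, much faster than the hindered triisopropylsilyl ether of the less acidic ring B phenol. Acetic acid buffers the medium so that the beta-hydroxy ketone neither undergoes retro-aldol cleavage nor epimerises at the alkoxy carbon.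

Step 7
Reactants: 11 (2R,3S)-1-[2,6-dihydroxy-4-(3-methylbut-2-enyloxy)phenyl]-3-hydroxy-2-(4-methoxybenzyloxy)-3-[3-methoxy-4-(triisopropylsilyloxy)phenyl]propan-1-one
Product: 12 (2R,3R)-5-hydroxy-3-(4-methoxybenzyloxy)-2-[3-methoxy-4-(triisopropylsilyloxy)phenyl]-7-(3-methylbut-2-enyloxy)chroman-4-one
Conditions: PPh3 (1.5 equiv), DIAD (1.5 equiv), THF (0.02 M), 0 °C → rt
Reagents that add atoms: none
Why: Intramolecular Mitsunobu etherification: the benzylic hydroxyl, the only free alcohol, is activated as the oxyphosphonium ion and displaced by a ring A phenoxide in a 6-exo-tet SN2 closure of O1–C2 with inversion, turning the (S)-carbinol of the syn adduct into the (2R) centre trans to the C3 oxygen. The two ring A phenols are equivalent and C3 is not touched.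

Step 8
Reactants: 12 (2R,3R)-5-hydroxy-3-(4-methoxybenzyloxy)-2-[3-methoxy-4-(triisopropylsilyloxy)phenyl]-7-(3-methylbut-2-enyloxy)chroman-4-one
Product: 13 (2R,3R)-3,5-dihydroxy-2-[3-methoxy-4-(triisopropylsilyloxy)phenyl]-7-(3-methylbut-2-enyloxy)chroman-4-one
Conditions: DDQ (1.3 equiv), CH2Cl2/pH 7 phosphate buffer (10:1), 0 °C
Reagents that add atoms: none
Why: Oxidative cleavage of the 4-methoxybenzyl ether by DDQ (charge-transfer complex, benzylic hydride abstraction, hydrolysis of the oxocarbenium ion) in a buffered two-phase medium. The aryl prenyl ether oxygen is deactivated by the para carbonyl group and ring B is still silylated, so neither is expected to compete.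

Step 9
Reactants: 13 (2R,3R)-3,5-dihydroxy-2-[3-methoxy-4-(triisopropylsilyloxy)phenyl]-7-(3-methylbut-2-enyloxy)chroman-4-one
Product: 14 (2R,3R)-3,5-dihydroxy-2-(4-hydroxy-3-methoxyphenyl)-7-(3-methylbut-2-enyloxy)chroman-4-one
Conditions: TBAF (1.2 equiv), AcOH (1.5 equiv), THF, 0 °C
Reagents that add atoms: none
Why: Fluoride-mediated cleavage of the aryl silyl ether; buffering with acetic acid keeps the liberated 4'-phenol protonated, which should avoid ring opening to the quinone methide (C2 epimerisation) and aerial oxidation to the flavonol.

## Compound list

1 | 1-(2,4,6-trihydroxyphenyl)ethanone | CC(=O)c1c(O)cc(O)cc1O | starting material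
2 | 1-bromo-3-methylbut-2-ene (prenyl bromide) | CC(C)=CCBr | starting material
3 | 1-[2,6-dihydroxy-4-(3-methylbut-2-enyloxy)phenyl]ethanone | CC(=O)c1c(O)cc(OCC=C(C)C)cc1O | intermediate
4 | 1-[2,6-bis(tert-butyldimethylsilyloxy)-4-(3-methylbut-2-enyloxy)phenyl]ethanone | CC(=O)c1c(O[Si](C)(C)C(C)(C)C)cc(OCC=C(C)C)cc1O[Si](C)(C)C(C)(C)C | intermediate
5 | 1-[2,6-bis(tert-butyldimethylsilyloxy)-4-(3-methylbut-2-enyloxy)phenyl]-4,4,4-trifluorobutane-1,3-dione | O=C(CC(=O)C(F)(F)F)c1c(O[Si](C)(C)C(C)(C)C)cc(OCC=C(C)C)cc1O[Si](C)(C)C(C)(C)C | intermediate (not isolated)
6 | 2-diazo-1-[2,6-bis(tert-butyldimethylsilyloxy)-4-(3-methylbut-2-enyloxy)phenyl]ethanone | [N-]=[N+]=CC(=O)c1c(O[Si](C)(C)C(C)(C)C)cc(OCC=C(C)C)cc1O[Si](C)(C)C(C)(C)C | intermediate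
7 | 4-hydroxy-3-methoxybenzaldehyde (vanillin) | COc1cc(C=O)ccc1O | starting material
8 | 3-methoxy-4-(triisopropylsilyloxy)benzaldehyde | COc1cc(C=O)ccc1O[Si](C(C)C)(C(C)C)C(C)C | intermediate
9 | (4-methoxyphenyl)methanol | COc1ccc(CO)cc1 | starting material
10 | (2R,3S)-1-[2,6-bis(tert-butyldimethylsilyloxy)-4-(3-methylbut-2-enyloxy)phenyl]-3-hydroxy-2-(4-methoxybenzyloxy)-3-[3-methoxy-4-(triisopropylsilyloxy)phenyl]propan-1-one | COc1cc([C@H](O)[C@@H](OCc3ccc(OC)cc3)C(=O)c2c(O[Si](C)(C)C(C)(C)C)cc(OCC=C(C)C)cc2O[Si](C)(C)C(C)(C)C)ccc1O[Si](C(C)C)(C(C)C)C(C)C | intermediate
11 | (2R,3S)-1-[2,6-dihydroxy-4-(3-methylbut-2-enyloxy)phenyl]-3-hydroxy-2-(4-methoxybenzyloxy)-3-[3-methoxy-4-(triisopropylsilyloxy)phenyl]propan-1-one | COc1cc([C@H](O)[C@@H](OCc3ccc(OC)cc3)C(=O)c2c(O)cc(OCC=C(C)C)cc2O)ccc1O[Si](C(C)C)(C(C)C)C(C)C | intermediate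
12 | (2R,3R)-5-hydroxy-3-(4-methoxybenzyloxy)-2-[3-methoxy-4-(triisopropylsilyloxy)phenyl]-7-(3-methylbut-2-enyloxy)chroman-4-one | COc1cc([C@H]2Oc3cc(OCC=C(C)C)cc(O)c3C(=O)[C@@H]2OCc2ccc(OC)cc2)ccc1O[Si](C(C)C)(C(C)C)C(C)C | intermediate
13 | (2R,3R)-3,5-dihydroxy-2-[3-methoxy-4-(triisopropylsilyloxy)phenyl]-7-(3-methylbut-2-enyloxy)chroman-4-one | COc1cc([C@H]2Oc3cc(OCC=C(C)C)cc(O)c3C(=O)[C@@H]2O)ccc1O[Si](C(C)C)(C(C)C)C(C)C | intermediate
14 | (2R,3R)-3,5-dihydroxy-2-(4-hydroxy-3-methoxyphenyl)-7-(3-methylbut-2-enyloxy)chroman-4-one | COc1cc([C@H]2Oc3cc(OCC=C(C)C)cc(O)c3C(=O)[C@@H]2O)ccc1O | target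

## Step count and least certain steps

Total: 9 steps. Longest linear sequence: 8 steps (steps 1, 2, 3, 5, 6, 7, 8, 9); step 4 is a one-step side branch.

**Step 5 (key step).** The most likely failure is a premature 1,2-proton shift of the enol before the aldehyde is captured, because the carbonyl group of 8 is deactivated by its para silyloxy donor. Poor facial or syn/anti control by the zirconium complex is the second concern, since the diazoketone is hindered and lies at the edge of the usual substrate range. The fallback separates the two bond formations. It sets out from 6 and 9, which with Rh2(OAc)4 alone (CH2Cl2, rt) should give the O–H insertion product 2-(4-methoxybenzyloxy)-1-[2,6-bis(tert-butyldimethylsilyloxy)-4-(3-methylbut-2-enyloxy)phenyl]ethanone F1; this is also the by-product of a failed trapping, so such material is not lost. F1 would then be converted into its Z boron enolate with the matched antipode of diisopinocampheylboron triflate and iPr2NEt at −78 °C and combined with 8 in a chiral boron enolate syn-aldol reaction through a closed chair, followed by pH 7 buffered peroxide work-up. The fallback comes back to the route at 10.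

**Step 7.** The most likely failures are ionisation of the activated benzylic C–O bond, which the electron-rich ring B encourages and which would erode the inversion, and E1cB loss across C2–C3 to a chalcone, which would destroy C3. The fallback sets out from 10, before the desilylation of step 6. The only free hydroxyl would be sulfonylated (MsCl, Et3N, CH2Cl2, −40 °C) to the (2R,3S)-methanesulfonate F2, which is used cold without purification. CsF in DMF at −20 °C would then unmask a ring A phenoxide directly beside the leaving group, so that an intramolecular Williamson SN2 closure (6-exo-tet, inversion) outruns ionisation. The fallback comes back to the route at 12 and bypasses 11.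

**Step 3.** The most likely failures are migration of an ortho silyl group to the lithium enolate oxygen and loss of a silyl group during the aqueous amine stage, because aryl silyl ethers ortho to a carbonyl group are good silyl donors. The fallback avoids a free enolate. It sets out from 4, which on soft enolisation (Me3SiOTf, Et3N, CH2Cl2, 0 °C) should give the trimethylsilyl enol ether [1-[2,6-bis(tert-butyldimethylsilyloxy)-4-(3-methylbut-2-enyloxy)phenyl]ethenyloxy]trimethylsilane F3. NBS in THF at −78 °C would convert it into 2-bromo-1-[2,6-bis(tert-butyldimethylsilyloxy)-4-(3-methylbut-2-enyloxy)phenyl]ethanone F4. N,N'-ditosylhydrazine and DBU in THF at 0 °C (N-alkylation, then twofold loss of sulfinate, as known for alpha-bromo carbonyl compounds) would then bring the fallback back to the route at 6.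

**Step 8.** The most likely failure is oxidation at a site other than the 4-methoxybenzyl group: hydride abstraction from the allylic O–CH2 of the prenyl ether or from C2–H next to the electron-rich ring B. The fallback replaces the oxidant by a chelation-directed Lewis acid cleavage. It sets out from 12, which would be treated with MgBr2·OEt2 and Me2S in CH2Cl2 at rt; magnesium bridging the C4 carbonyl oxygen and O3 activates only this benzylic ether, and the sulfide takes up the 4-methoxybenzyl cation. The fallback comes back to the route at 13 and makes no new compound (F0).

## Further compounds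

F1 | step 5 | 2-(4-methoxybenzyloxy)-1-[2,6-bis(tert-butyldimethylsilyloxy)-4-(3-methylbut-2-enyloxy)phenyl]ethanone | COc1ccc(COCC(=O)c2c(O[Si](C)(C)C(C)(C)C)cc(OCC=C(C)C)cc2O[Si](C)(C)C(C)(C)C)cc1
F2 | step 7 | (2R,3S)-methanesulfonate of 10 at the benzylic oxygen | COc1cc([C@H](OS(C)(=O)=O)[C@@H](OCc3ccc(OC)cc3)C(=O)c2c(O[Si](C)(C)C(C)(C)C)cc(OCC=C(C)C)cc2O[Si](C)(C)C(C)(C)C)ccc1O[Si](C(C)C)(C(C)C)C(C)C
F3 | step 3 | [1-[2,6-bis(tert-butyldimethylsilyloxy)-4-(3-methylbut-2-enyloxy)phenyl]ethenyloxy]trimethylsilane | C=C(O[Si](C)(C)C)c1c(O[Si](C)(C)C(C)(C)C)cc(OCC=C(C)C)cc1O[Si](C)(C)C(C)(C)C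
F4 | step 3 | 2-bromo-1-[2,6-bis(tert-butyldimethylsilyloxy)-4-(3-methylbut-2-enyloxy)phenyl]ethanone | BrCC(=O)c1c(O[Si](C)(C)C(C)(C)C)cc(OCC=C(C)C)cc1O[Si](C)(C)C(C)(C)C
F0 | step 8 | none | none
A1 | alternative 1 | 2,3-trans flavan-3,4-diol acetonide with 5,7-dibenzyl ethers and a 4'-triisopropylsilyl ether | COc1cc([C@H]2Oc3cc(OCc4ccccc4)cc(OCc4ccccc4)c3[C@@H]3OC(C)(C)O[C@@H]32)ccc1O[Si](C(C)C)(C(C)C)C(C)C
A2 | alternative 1 | open-chain 2-bromo-4,6-dibenzyloxyphenyl triol acetonide with a free benzylic hydroxyl, configured as in A1 | COc1cc([C@@H](O)[C@H]2OC(C)(C)O[C@H]2c2c(Br)cc(OCc3ccccc3)cc2OCc2ccccc2)ccc1O[Si](C(C)C)(C(C)C)C(C)C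
A3 | alternative 2 | 2,3-trans-3-boryl-4-methoxyflavan (pinacol boronate, C4 configuration immaterial) | COc1cc([C@H]2Oc3cc(OCC=C(C)C)cc(O[Si](C)(C)C(C)(C)C)c3[C@@H](OC)[C@@H]2B2OC(C)(C)C(C)(C)O2)ccc1O[Si](C)(C)C(C)(C)C
A4 | alternative 2 | 2-hydroxy-4-(3-methylbut-2-enyloxy)-6-(tert-butyldimethylsilyloxy)benzaldehyde | O=Cc1c(O)cc(OCC=C(C)C)cc1O[Si](C)(C)C(C)(C)C
A5 | alternative 2 | (E)-2-[4-(tert-butyldimethylsilyloxy)-3-methoxystyryl]-4,4,5,5-tetramethyl-1,3,2-dioxaborolane | COc1cc(/C=C/B2OC(C)(C)C(C)(C)O2)ccc1O[Si](C)(C)C(C)(C)C
A6 | alternative 2 | 6-(methoxymethylene)-3-(3-methylbut-2-enyloxy)-5-(tert-butyldimethylsilyloxy)cyclohexa-2,4-dien-1-one (transient ortho-quinone methide) | COC=C1C(=O)C=C(OCC=C(C)C)C=C1O[Si](C)(C)C(C)(C)C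
A7 | alternative 3 | 2,3-trans-3,4-cis flavan-3,4-diol bis(tert-butyldimethylsilyl) ether | COc1cc([C@H]2Oc3cc(OCC=C(C)C)cc(O[Si](C)(C)C(C)(C)C)c3[C@H](O)[C@@H]2O)ccc1O[Si](C)(C)C(C)(C)C
A8 | alternative 3 | (R)-2-[2-formyl-5-(3-methylbut-2-enyloxy)-3-(tert-butyldimethylsilyloxy)phenoxy]-2-[4-(tert-butyldimethylsilyloxy)-3-methoxyphenyl]acetaldehyde | COc1cc([C@H](C=O)Oc2cc(OCC=C(C)C)cc(O[Si](C)(C)C(C)(C)C)c2C=O)ccc1O[Si](C)(C)C(C)(C)C
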